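**Plan**

- Locants: decalin 1 = ring A (C1–C5, C10) fused to ring B (C5–C10), C11 = ArCH2 on C9; decalin 2 = ring C (C5′–C10′) fused to ring D (C1′–C5′, C10′); La–Lb = the CH2CH2 link C4–La–Lb–C9′.
- Retrosynthesis: (a) both O–SO3H bonds; (b) C11–C(aryl), by decarboxylative radical addition of the C9–CH2–CO2H acid to p-benzoquinone. This works because C11 is a primary carbon on quaternary C9 (a neopentyl radical that cannot epimerise a stereocentre) and the arene is a 1,4-dioxygenated ring, i.e. a quinone at the right oxidation level. (c) C4–La, by acylation of the C6 alcohol and Ireland–Claisen rearrangement, which joins the two decalins; (d) ring A (C4=C5 aldol, C10–C1 conjugate addition) and ring C (C9′–C10′ enolate alkenylation, C5′–C6′ allylic substitution).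
- Forward, decalin 2: ring D is bought (4,4-dimethylcyclohexenone) → side chain at C5′ → ring C closed → chain then methyl at C9′ → methyl at C8′ → acid 17.
- Forward, decalin 1: ring B from a 2-substituted cyclohexenone (C8, C9) → transposed enone → side chain at C10 → ring A by aldol → allylic alcohol 31; then ester with 17, Claisen, decarboxylation, release of the C11 acid, radical coupling, reduction, sulfation.
- Stereochemistry: C5′ from CBS reduction plus anti-SN2′ transfer; C9′ by axial methylation of the dienolate (cis to H-5′); C8′ by hydrogenation anti to the axial 9′-methyl; C8 by ligand-controlled conjugate methylation; C9 by anti enolate methylation; C10 by conjugate addition trans to the 8-methyl; C4 by CBS reduction at C6 plus suprafacial [3,3] transfer.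

Key step: step 23

Remark: the target is written as the free bis(hydrogen sulfate) (it would be stored as its disodium salt); 2-iodocyclohex-2-en-1-one, the zinc reagent of step 11 and both halo ketals are taken as purchased.

**Route**

Step 1
Reactants: 1 4,4-dimethylcyclohex-2-en-1-one
Product: 3 2-bromo-4,4-dimethylcyclohex-2-en-1-one, via dibromo ketone 2 (not isolated)
Conditions: Br2, CH2Cl2, 0 °C; then Et3N, 0 °C to rt
Reagents that add atoms: bromine, BrBr
Why: bromine adds to the enone C=C and the amine removes HBr from the α,β-dibromide (addition–elimination α-bromination of an enone), leaving bromine on the α-carbon only.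

Step 2
Reactants: 3 2-bromo-4,4-dimethylcyclohex-2-en-1-one
Product: 4 (1R)-2-bromo-4,4-dimethylcyclohex-2-en-1-ol
Conditions: (S)-2-methyl-CBS-oxazaborolidine (10 mol%), BH3·SMe2, THF, −20 °C
Reagents that add atoms: none
Why: Corey–Bakshi–Shibata reduction, in which the bromovinyl side acts as the large group so that the catalyst alone should fix the carbinol centre (2-bromoenones are standard substrates).

Step 3
Reactants: 4 (1R)-2-bromo-4,4-dimethylcyclohex-2-en-1-ol
Product: 5 (1R)-2-bromo-4,4-dimethylcyclohex-2-en-1-yl pyridine-2-carboxylate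
Conditions: picolinic acid, EDC·HCl, DMAP (cat.), CH2Cl2, rt
Reagents that add atoms: pyridine-2-carboxylic acid, OC(=O)c1ccccn1
Why: carbodiimide (Steglich) esterification installs the chelating leaving group needed for the next step without touching the stereocentre.

Step 4
Reactants: 5 (1R)-2-bromo-4,4-dimethylcyclohex-2-en-1-yl pyridine-2-carboxylate; 6 2-(2-bromoethyl)-2-methyl-1,3-dioxolane
Product: 9 4-[(1R)-2-bromo-6,6-dimethylcyclohex-2-en-1-yl]butan-2-one, via Grignard reagent 7 (not isolated), via ketal 8 (not isolated)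
Conditions: 6, Mg, THF, 30 °C; then 5, CuBr·SMe2 (0.5 equiv), THF, −78 to 0 °C; then 1 M HCl, THF, rt
Reagents that add atoms: water, O
Why: picolinate-directed copper-mediated anti-SN2′ allylic substitution, in which the organocopper attacks the γ-carbon (C5′) on the face opposite the C–O bond so that the carbinol centre of 5 becomes the C5′–H centre, after which aqueous acid unmasks the methyl ketone.

Step 5
Reactants: 9 4-[(1R)-2-bromo-6,6-dimethylcyclohex-2-en-1-yl]butan-2-one
Product: 11 (4aR)-5,5-dimethyl-4,4a,5,6,7,8-hexahydronaphthalen-2(3H)-one, via deconjugated ketone 10 (not isolated)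
Conditions: Pd(PPh3)4 (10 mol%), KOtBu, THF, 65 °C
Reagents that add atoms: none
Why: palladium-catalysed intramolecular α-alkenylation of a ketone enolate by the vinyl bromide closes ring C through the methyl carbon (the CH2 enolate would give a four-membered ring), and the β,γ-enone conjugates under the base while C5′, which is not α to the carbonyl, is untouched.

Step 6
Reactants: 11 (4aR)-5,5-dimethyl-4,4a,5,6,7,8-hexahydronaphthalen-2(3H)-one
Product: 13 methyl 3-[(4aR)-5,5-dimethyl-2-oxo-2,3,4,4a,5,6,7,8-octahydronaphthalen-1-yl]propanoate, via dienamine 12 (not isolated)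
Conditions: pyrrolidine, PhH, reflux (Dean–Stark); then methyl acrylate, dioxane, reflux; then AcOH, NaOAc, H2O, reflux
Reagents that add atoms: methyl acrylate, C=CC(=O)OC; water, O
Why: Stork enamine Michael reaction, in which the heteroannular dienamine reacts at its α-carbon (C9′) and hydrolysis returns the α-substituted enone carrying the La–Lb–CO2Me chain.

Step 7
Reactants: 13 methyl 3-[(4aR)-5,5-dimethyl-2-oxo-2,3,4,4a,5,6,7,8-octahydronaphthalen-1-yl]propanoate
Product: 14 methyl 3-[(4aR)-1,5,5-trimethyl-2-oxo-1,2,3,4,4a,5,6,7-octahydronaphthalen-1-yl]propanoate (1-methyl cis to H-4a)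
Conditions: KOtBu, MeI, tBuOH–THF, 0 °C
Reagents that add atoms: iodomethane, CI
Why: deconjugative α-alkylation of the enone, in which the dienolate formed through C1′–H (C5′–H is shielded by the C4′ gem-dimethyl group) is methylated at C9′ along the axial, chair-forming trajectory on the face of axial H-5′, making C9′ quaternary and moving the alkene to C1′=C10′.

Step 8
Reactants: 14 methyl 3-[(4aR)-1,5,5-trimethyl-2-oxo-1,2,3,4,4a,5,6,7-octahydronaphthalen-1-yl]propanoate
Product: 15 methyl 3-[(4aR)-1,5,5-trimethyl-2-methylidene-1,2,3,4,4a,5,6,7-octahydronaphthalen-1-yl]propanoate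
Conditions: Zn, CH2Br2, TiCl4, THF–CH2Cl2, 0 °C to rt
Reagents that add atoms: dibromomethane, BrCBr
Why: Lombardo methylenation, a non-basic titanium–zinc methylene transfer that works on hindered α-quaternary ketones and leaves the ester alone.

Step 9
Reactants: 15 methyl 3-[(4aR)-1,5,5-trimethyl-2-methylidene-1,2,3,4,4a,5,6,7-octahydronaphthalen-1-yl]propanoate
Product: 16 methyl 3-[(4aR)-1,2,5,5-tetramethyl-1,2,3,4,4a,5,6,7-octahydronaphthalen-1-yl]propanoate (1-Me 2-Me H-4a mutually cis)
Conditions: H2 (1 atm), PtO2 (cat.), EtOAc, rt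
Reagents that add atoms: none
Why: heterogeneous hydrogenation of the exocyclic 1,1-disubstituted alkene from the face opposite the axial C9′ methyl should give the equatorial 8′-methyl cis to the 9′-methyl, while the hindered trisubstituted C1′=C10′ bond is left.

Step 10
Reactants: 16 methyl 3-[(4aR)-1,2,5,5-tetramethyl-1,2,3,4,4a,5,6,7-octahydronaphthalen-1-yl]propanoate
Product: 17 3-[(4aR)-1,2,5,5-tetramethyl-1,2,3,4,4a,5,6,7-octahydronaphthalen-1-yl]propanoic acid
Conditions: LiOH, THF–MeOH–H2O, rt; then 1 M HCl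
Reagents that add atoms: lithium hydroxide, [Li+].[OH-]
Why: saponification of an unhindered primary methyl ester.

Step 11
Reactants: 18 2-iodocyclohex-2-en-1-one
Product: 19 tert-butyl 2-(6-oxocyclohex-1-en-1-yl)acetate
Conditions: ClZnCH2CO2tBu (0.5 M in Et2O), Pd2(dba)3 (dba = dibenzylideneacetone, 2 mol%), XPhos (8 mol%), THF, rt
Reagents that add atoms: (2-tert-butoxy-2-oxoethyl)zinc chloride, CC(C)(C)OC(=O)C[Zn]Cl
Why: Negishi coupling of an α-iodoenone with a Reformatsky-type zinc enolate puts the future C11–CO2 unit on C9.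

Step 12
Reactants: 19 tert-butyl 2-(6-oxocyclohex-1-en-1-yl)acetate
Product: 21 tert-butyl 2-[(1R,2R)-1,2-dimethyl-6-oxocyclohexyl]acetate, via aluminium enolate 20 (not isolated)
Conditions: Me3Al, Cu(O2CC4H3S) (copper thiophene-2-carboxylate, 2 mol%), O,O′-(1,1′-binaphthalene-2,2′-diyl) N,N-bis(1-phenylethyl)phosphoramidite (4 mol%, the enantiomer giving the 2R centre), Et2O, −30 °C; then MeLi, THF–DMPU, −78 °C; MeI, −78 to 0 °C
Reagents that add atoms: trimethylaluminium, C[Al](C)C; iodomethane, CI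
Why: copper-catalysed asymmetric conjugate addition sets C8 under ligand control, and the tetrasubstituted enolate is methylated anti to the new C8 methyl (held pseudoaxial by A(1,2) strain), which should give the trans-dimethyl pattern with the acetate arm cis to the C8 methyl.

Step 13
Reactants: 21 tert-butyl 2-[(1R,2R)-1,2-dimethyl-6-oxocyclohexyl]acetate
Product: 22 tert-butyl 2-[(1R,6R)-1,6-dimethyl-2-(trifluoromethanesulfonyloxy)cyclohex-2-en-1-yl]acetate
Conditions: KN(SiMe3)2, PhNTf2, THF, −78 °C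
Reagents that add atoms: N-phenylbis(trifluoromethanesulfonimide), O=S(=O)(N(c1ccccc1)S(=O)(=O)C(F)(F)F)C(F)(F)F
Why: enol triflate formation, regiospecific because the ketone can enolise only toward C5 (C9 is quaternary).

Step 14
Reactants: 22 tert-butyl 2-[(1R,6R)-1,6-dimethyl-2-(trifluoromethanesulfonyloxy)cyclohex-2-en-1-yl]acetate
Product: 23 tert-butyl 2-[(1R,6R)-1,6-dimethylcyclohex-2-en-1-yl]acetate
Conditions: Pd(OAc)2 (5 mol%), PPh3, HCO2H, Bu3N, DMF, 60 °C
Reagents that add atoms: none
Why: palladium-catalysed formate reduction of the enol triflate gives the C5=C10 alkene at a defined position.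

Step 15
Reactants: 23 tert-butyl 2-[(1R,6R)-1,6-dimethylcyclohex-2-en-1-yl]acetate
Product: 24 tert-butyl 2-[(1R,6R)-1,6-dimethyl-4-oxocyclohex-2-en-1-yl]acetate
Conditions: Rh2(caprolactamate)4 (1 mol%), tBuOOH (70% aq.), K2CO3 (cat.), CH2Cl2, rt
Reagents that add atoms: tert-butyl hydroperoxide, CC(C)(C)OO
Why: allylic C–H oxidation, where C6 is the only allylic CH2 (C9 is quaternary) and the allyl radical should be oxygenated at C6, the terminus remote from the quaternary centre, giving the transposed enone.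

Step 16
Reactants: 24 tert-butyl 2-[(1R,6R)-1,6-dimethyl-4-oxocyclohex-2-en-1-yl]acetate; 25 2-(3-chloropropyl)-2-methyl-1,3-dioxolane
Product: 28 tert-butyl 2-{1,6-dimethyl-2-[3-(2-methyl-1,3-dioxolan-2-yl)propyl]-4-oxocyclohexyl}acetate (2-alkyl trans to 6-Me; cis to 1-Me), via Grignard reagent 26 (not isolated), via silyl enol ether 27 (not isolated)
Conditions: 25, Mg, THF, reflux; then 24, CuBr·SMe2 (10 mol%), Me3SiCl, THF, −78 °C; then K2CO3 (cat.), MeOH, 0 °C
Reagents that add atoms: none
Why: copper-catalysed conjugate addition, in which the nucleophile enters C10 anti to the pseudoaxial acetate arm on C9 and trans to the C8 methyl (the trans-3,5 rule for 5-substituted cyclohexenones), both effects pointing to the same face.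

Step 17
Reactants: 28 tert-butyl 2-{1,6-dimethyl-2-[3-(2-methyl-1,3-dioxolan-2-yl)propyl]-4-oxocyclohexyl}acetate
Product: 30 tert-butyl 2-(1,2,5-trimethyl-4-oxo-1,2,3,4,6,7,8,8a-octahydronaphthalen-1-yl)acetate (1-Me trans to 2-Me; H-8a cis to 2-Me), via diketone 29 (not isolated)
Conditions: 1 M HCl, THF, rt; then KOtBu (20 mol%), tBuOH, 40 °C
Reagents that add atoms: water, O
Why: ketal hydrolysis then intramolecular aldol condensation of the 1,7-diketone, in which only attack of C5 on the methyl ketone gives a six-membered ring that can dehydrate (to the C4=C5 enone), and C10, being β to the ring ketone, cannot epimerise.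

Step 18
Reactants: 30 tert-butyl 2-(1,2,5-trimethyl-4-oxo-1,2,3,4,6,7,8,8a-octahydronaphthalen-1-yl)acetate
Product: 31 tert-butyl 2-(4-hydroxy-1,2,5-trimethyl-1,2,3,4,6,7,8,8a-octahydronaphthalen-1-yl)acetate (4-OH cis to H-8a)
Conditions: (R)-2-methyl-CBS-oxazaborolidine (20 mol%), BH3·SMe2, THF, −30 °C
Reagents that add atoms: none
Why: Corey–Bakshi–Shibata 1,2-reduction of an α-substituted enone (alkenyl side large, C7H2 side small), in which catalyst control is expected to override the modest substrate bias and place the C6 hydroxyl on the face of H-10.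

Step 19
Reactants: 31 tert-butyl 2-(4-hydroxy-1,2,5-trimethyl-1,2,3,4,6,7,8,8a-octahydronaphthalen-1-yl)acetate; 17 3-[(4aR)-1,2,5,5-tetramethyl-1,2,3,4,4a,5,6,7-octahydronaphthalen-1-yl]propanoic acid
Product: 32 C6 ester of 31 acylated by 17 (decalin 1–O–CO–La–Lb–decalin 2)
Conditions: EDC·HCl, DMAP, CH2Cl2, rt
Reagents that add atoms: none
Why: carbodiimide (Steglich) esterification joins the two decalins through an easily formed C–O bond ahead of the C–C bond formation.

Step 20
Reactants: 32 C6 ester of 31 acylated by 17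
Product: 35 La-carboxylic acid (C4–La bond formed; both La epimers; C5=C6; tert-butyl ester on C11), via silyl ketene acetal 33 (not isolated), via silyl ester 34 (not isolated)
Conditions: LiN(iPr)2 (2.5 equiv), Me3SiCl–Et3N, THF, −78 °C to rt; then 70 °C; then dilute HCl work-up
Reagents that add atoms: none
Why: Ireland–Claisen rearrangement, a suprafacial [3,3] shift that carries the configuration of the C6–O bond to C4 (the new C4–La bond forms on the face of H-10 whether the transition state is chair or boat), makes C4 quaternary and places the alkene at C5=C6.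

Step 21
Reactants: 35 La-carboxylic acid
Product: 37 tert-butyl ester of the complete carbon skeleton (C4–La–Lb–C9′; CO2tBu on C11), via thiohydroxamate ester 36 (not isolated)
Conditions: 1-hydroxypyridine-2(1H)-thione, DCC, DMAP (cat.), CH2Cl2, 0 °C, dark; then tBuSH, hν (tungsten lamp), rt
Reagents that add atoms: none
Why: Barton reductive decarboxylation, in which the secondary La radical is reduced by the thiol faster than it can add to either alkene (only four-membered or 5-endo closures are available), removing the carboxyl group that served the rearrangement.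

Step 22
Reactants: 37 tert-butyl ester of the complete carbon skeleton
Product: 39 C11 carboxylic acid (decalin 1 C9–CH2–CO2H), via silyl ester 38 (not isolated)
Conditions: Me3SiOTf, 2,6-lutidine, CH2Cl2, 0 °C to rt; then H2O–MeOH
Reagents that add atoms: none
Why: silyl triflate-mediated cleavage of the tert-butyl ester under buffered, non-protic conditions spares the two acid-sensitive trisubstituted alkenes.

Step 23
Reactants: 39 C11 carboxylic acid; 40 p-benzoquinone
Product: 43 2-alkyl-3-(pyridin-2-ylsulfanyl)-1,4-benzoquinone (alkyl = C11 of the bis-decalin), via thiohydroxamate ester 41 (not isolated), via thio hydroquinone 42 (not isolated)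
Conditions: 1-hydroxypyridine-2(1H)-thione, DCC, DMAP (cat.), CH2Cl2, 0 °C, dark; then 40 (5 equiv), hν (tungsten lamp), CH2Cl2, 0 °C
Reagents that add atoms: 1-hydroxypyridine-2(1H)-thione, On1ccccc1=S
Why: Photolysis cleaves the N–O bond of thiohydroxamate ester 41, the acyloxy radical loses CO2, and the primary C11 radical adds to a ring carbon of p-benzoquinone 40; the adduct radical takes the 2-pyridylthio group from a second molecule of 41 (chain transfer), the dihydroquinone tautomerises to 42, and excess 40 oxidises it to quinone 43. The closest known reaction type is the Barton decarboxylative radical addition to quinones, which is documented for primary neopentyl-type radicals. The step closes no ring and creates no stereocentre: the radical sits on C11, one carbon away from quaternary C9, so C9 cannot epimerise, and β-scission would require breaking a ring C–C bond. The selectivity needed is addition to the quinone in preference to recombination with the pyridylthio radical or attack on the C5=C6 and C1′=C10′ alkenes; it is secured by the excess of the electron-poor quinone (polarity-matched with the nucleophilic alkyl radical), by the low radical concentration of a chain process, and by geometry (only 4-exo or 5-endo closures onto C5=C6 are possible). Because 40 is symmetrical there is no regiochemical question, and the 1,4-dioxygen pattern of the aromatic ring arrives at the correct oxidation level without protecting groups.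

Step 24
Reactants: 43 2-alkyl-3-(pyridin-2-ylsulfanyl)-1,4-benzoquinone
Product: 44 2-alkylbenzene-1,4-diol
Conditions: Raney Ni, EtOH, rt, under Ar
Reagents that add atoms: none
Why: Raney nickel hydrogenolysis removes the pyridylthio helper and reduces the quinone to the hydroquinone in one operation, while the hindered trisubstituted alkenes should survive.

Step 25
Reactants: 44 2-alkylbenzene-1,4-diol
Product: 45 target
Conditions: SO3·pyridine (10 equiv), pyridine, 60 °C; then acidic ion-exchange resin (H+ form), H2O–MeOH, 0 °C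
Reagents that add atoms: sulfur trioxide–pyridine complex, O=S(=O)([O-])[n+]1ccccc1
Why: O-sulfation of both phenols with the sulfur trioxide–amine complex, followed by ion exchange to the free bis(hydrogen sulfate).

**Compound list**

1 | 4,4-dimethylcyclohex-2-en-1-one | CC1(C)CCC(=O)C=C1 | starting material
2 | 2,3-dibromo-4,4-dimethylcyclohexan-1-one (diastereomer mixture) | CC1(C)CCC(=O)C(Br)C1Br | intermediate
3 | 2-bromo-4,4-dimethylcyclohex-2-en-1-one | CC1(C)CCC(=O)C(Br)=C1 | intermediate
4 | (1R)-2-bromo-4,4-dimethylcyclohex-2-en-1-ol | O[C@@H]1CCC(C)(C)C=C1Br | intermediate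
5 | (1R)-2-bromo-4,4-dimethylcyclohex-2-en-1-yl pyridine-2-carboxylate | O=C(O[C@@H]1CCC(C)(C)C=C1Br)c1ccccn1 | intermediate
6 | 2-(2-bromoethyl)-2-methyl-1,3-dioxolane | CC1(CCBr)OCCO1 | starting material
7 | [2-(2-methyl-1,3-dioxolan-2-yl)ethyl]magnesium bromide | CC1(CC[Mg]Br)OCCO1 | intermediate
8 | 2-{2-[(1R)-2-bromo-6,6-dimethylcyclohex-2-en-1-yl]ethyl}-2-methyl-1,3-dioxolane | CC1(CC[C@H]2C(Br)=CCCC2(C)C)OCCO1 | intermediate
9 | 4-[(1R)-2-bromo-6,6-dimethylcyclohex-2-en-1-yl]butan-2-one | CC(=O)CC[C@H]1C(Br)=CCCC1(C)C | intermediate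
10 | (4aR)-5,5-dimethyl-3,4,4a,5,6,7-hexahydronaphthalen-2(1H)-one | O=C1CC2=CCCC(C)(C)[C@H]2CC1 | intermediate
11 | (4aR)-5,5-dimethyl-4,4a,5,6,7,8-hexahydronaphthalen-2(3H)-one | O=C1C=C2CCCC(C)(C)[C@H]2CC1 | intermediate
12 | 1-[(4aR)-5,5-dimethyl-3,4,4a,5,6,7-hexahydronaphthalen-2-yl]pyrrolidine | C1CCN(C1)C1=CC2=CCCC(C)(C)[C@H]2CC1 | intermediate
13 | methyl 3-[(4aR)-5,5-dimethyl-2-oxo-2,3,4,4a,5,6,7,8-octahydronaphthalen-1-yl]propanoate | COC(=O)CCC1=C2CCCC(C)(C)[C@H]2CCC1=O | intermediate
14 | methyl 3-[(4aR)-1,5,5-trimethyl-2-oxo-1,2,3,4,4a,5,6,7-octahydronaphthalen-1-yl]propanoate (1-methyl cis to H-4a) | COC(=O)CC[C@@]1(C)C2=CCCC(C)(C)[C@H]2CCC1=O | intermediate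
15 | methyl 3-[(4aR)-1,5,5-trimethyl-2-methylidene-1,2,3,4,4a,5,6,7-octahydronaphthalen-1-yl]propanoate (1-methyl cis to H-4a) | COC(=O)CC[C@@]1(C)C2=CCCC(C)(C)[C@H]2CCC1=C | intermediate
16 | methyl 3-[(4aR)-1,2,5,5-tetramethyl-1,2,3,4,4a,5,6,7-octahydronaphthalen-1-yl]propanoate (1-Me, 2-Me and H-4a mutually cis) | COC(=O)CC[C@@]1(C)C2=CCCC(C)(C)[C@H]2CC[C@@H]1C | intermediate
17 | 3-[(4aR)-1,2,5,5-tetramethyl-1,2,3,4,4a,5,6,7-octahydronaphthalen-1-yl]propanoic acid (same configuration as 16) | OC(=O)CC[C@@]1(C)C2=CCCC(C)(C)[C@H]2CC[C@@H]1C | intermediate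
18 | 2-iodocyclohex-2-en-1-one | O=C1CCCC=C1I | starting material
19 | tert-butyl 2-(6-oxocyclohex-1-en-1-yl)acetate | CC(C)(C)OC(=O)CC1=CCCCC1=O | intermediate
20 | tert-butyl 2-[(6R)-2-(dimethylalumanyloxy)-6-methylcyclohex-1-en-1-yl]acetate | C[C@@H]1CCCC(O[Al](C)C)=C1CC(=O)OC(C)(C)C | intermediate
21 | tert-butyl 2-[(1R,2R)-1,2-dimethyl-6-oxocyclohexyl]acetate | C[C@@H]1CCCC(=O)[C@]1(C)CC(=O)OC(C)(C)C | intermediate
22 | tert-butyl 2-[(1R,6R)-1,6-dimethyl-2-(trifluoromethanesulfonyloxy)cyclohex-2-en-1-yl]acetate | C[C@@H]1CCC=C(OS(=O)(=O)C(F)(F)F)[C@]1(C)CC(=O)OC(C)(C)C | intermediate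
23 | tert-butyl 2-[(1R,6R)-1,6-dimethylcyclohex-2-en-1-yl]acetate | C[C@@H]1CCC=C[C@]1(C)CC(=O)OC(C)(C)C | intermediate
24 | tert-butyl 2-[(1R,6R)-1,6-dimethyl-4-oxocyclohex-2-en-1-yl]acetate | C[C@@H]1CC(=O)C=C[C@]1(C)CC(=O)OC(C)(C)C | intermediate
25 | 2-(3-chloropropyl)-2-methyl-1,3-dioxolane | CC1(CCCCl)OCCO1 | starting material
26 | [3-(2-methyl-1,3-dioxolan-2-yl)propyl]magnesium chloride | CC1(CCC[Mg]Cl)OCCO1 | intermediate
27 | tert-butyl 2-{1,6-dimethyl-2-[3-(2-methyl-1,3-dioxolan-2-yl)propyl]-4-(trimethylsilyloxy)cyclohex-3-en-1-yl}acetate (2-alkyl trans to 6-Me, cis to 1-Me) | C[C@@H]1CC(O[Si](C)(C)C)=C[C@@H](CCCC2(C)OCCO2)[C@]1(C)CC(=O)OC(C)(C)C | intermediate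
28 | tert-butyl 2-{1,6-dimethyl-2-[3-(2-methyl-1,3-dioxolan-2-yl)propyl]-4-oxocyclohexyl}acetate (2-alkyl trans to 6-Me, cis to 1-Me) | C[C@@H]1CC(=O)C[C@@H](CCCC2(C)OCCO2)[C@]1(C)CC(=O)OC(C)(C)C | intermediate
29 | tert-butyl 2-[1,6-dimethyl-4-oxo-2-(4-oxopentyl)cyclohexyl]acetate (configuration as 28) | C[C@@H]1CC(=O)C[C@@H](CCCC(C)=O)[C@]1(C)CC(=O)OC(C)(C)C | intermediate
30 | tert-butyl 2-(1,2,5-trimethyl-4-oxo-1,2,3,4,6,7,8,8a-octahydronaphthalen-1-yl)acetate (1-Me trans to 2-Me; H-8a cis to 2-Me and to the acetate arm) | C[C@@H]1CC(=O)C2=C(C)CCC[C@H]2[C@]1(C)CC(=O)OC(C)(C)C | intermediate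
31 | tert-butyl 2-(4-hydroxy-1,2,5-trimethyl-1,2,3,4,6,7,8,8a-octahydronaphthalen-1-yl)acetate (as 30; 4-OH cis to H-8a) | C[C@@H]1C[C@H](O)C2=C(C)CCC[C@H]2[C@]1(C)CC(=O)OC(C)(C)C | intermediate
32 | C6 ester of 31 acylated by 17 (decalin 1–O–CO–La–Lb–decalin 2) | C[C@@H]1C[C@H](OC(=O)CC[C@@]3(C)C4=CCCC(C)(C)[C@H]4CC[C@@H]3C)C2=C(C)CCC[C@H]2[C@]1(C)CC(=O)OC(C)(C)C | intermediate
33 | trimethylsilyl ketene acetal of 32 (C=C between the ester carbon and La) | C[C@@H]1C[C@H](OC(O[Si](C)(C)C)=CC[C@@]3(C)C4=CCCC(C)(C)[C@H]4CC[C@@H]3C)C2=C(C)CCC[C@H]2[C@]1(C)CC(=O)OC(C)(C)C | intermediate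
34 | trimethylsilyl ester of 35 | C[C@@H]1CC=C2[C@@H](CCC[C@@]2(C)C(C(=O)O[Si](C)(C)C)C[C@@]2(C)C3=CCCC(C)(C)[C@H]3CC[C@@H]2C)[C@]1(C)CC(=O)OC(C)(C)C | intermediate
35 | La-carboxylic acid: C4 bears methyl (trans to H-10) and CH(CO2H)–Lb–decalin 2 (cis to H-10; both La epimers); C5=C6; tert-butyl ester on C11 | C[C@@H]1CC=C2[C@@H](CCC[C@@]2(C)C(C(=O)O)C[C@@]2(C)C3=CCCC(C)(C)[C@H]3CC[C@@H]2C)[C@]1(C)CC(=O)OC(C)(C)C | intermediate
36 | 2-thioxopyridin-1(2H)-yl ester of 35 | C[C@@H]1CC=C2[C@@H](CCC[C@@]2(C)C(C(=O)On3ccccc3=S)C[C@@]2(C)C3=CCCC(C)(C)[C@H]3CC[C@@H]2C)[C@]1(C)CC(=O)OC(C)(C)C | intermediate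
37 | tert-butyl ester of the complete carbon skeleton (C4–La–Lb–C9′; CO2tBu on C11; all seven stereocentres as in the target) | C[C@@H]1CC=C2[C@@H](CCC[C@@]2(C)CC[C@@]2(C)C3=CCCC(C)(C)[C@H]3CC[C@@H]2C)[C@]1(C)CC(=O)OC(C)(C)C | intermediate
38 | trimethylsilyl ester of 39 | C[C@@H]1CC=C2[C@@H](CCC[C@@]2(C)CC[C@@]2(C)C3=CCCC(C)(C)[C@H]3CC[C@@H]2C)[C@]1(C)CC(=O)O[Si](C)(C)C | intermediate
39 | C11 carboxylic acid (decalin 1 C9–CH2–CO2H; stereocentres as in the target) | C[C@@H]1CC=C2[C@@H](CCC[C@@]2(C)CC[C@@]2(C)C3=CCCC(C)(C)[C@H]3CC[C@@H]2C)[C@]1(C)CC(=O)O | intermediate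
40 | p-benzoquinone (cyclohexa-2,5-diene-1,4-dione) | O=C1C=CC(=O)C=C1 | starting material
41 | 2-thioxopyridin-1(2H)-yl ester of 39 | C[C@@H]1CC=C2[C@@H](CCC[C@@]2(C)CC[C@@]2(C)C3=CCCC(C)(C)[C@H]3CC[C@@H]2C)[C@]1(C)CC(=O)On1ccccc1=S | intermediate
42 | 2-alkyl-3-(pyridin-2-ylsulfanyl)benzene-1,4-diol (alkyl = C11 of the bis-decalin) | C[C@@H]1CC=C2[C@@H](CCC[C@@]2(C)CC[C@@]2(C)C3=CCCC(C)(C)[C@H]3CC[C@@H]2C)[C@]1(C)Cc1c(O)ccc(O)c1Sc1ccccn1 | intermediate
43 | 2-alkyl-3-(pyridin-2-ylsulfanyl)cyclohexa-2,5-diene-1,4-dione (alkyl = C11 of the bis-decalin) | C[C@@H]1CC=C2[C@@H](CCC[C@@]2(C)CC[C@@]2(C)C3=CCCC(C)(C)[C@H]3CC[C@@H]2C)[C@]1(C)CC1=C(Sc2ccccn2)C(=O)C=CC1=O | intermediate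
44 | 2-alkylbenzene-1,4-diol | C[C@@H]1CC=C2[C@@H](CCC[C@@]2(C)CC[C@@]2(C)C3=CCCC(C)(C)[C@H]3CC[C@@H]2C)[C@]1(C)Cc1cc(O)ccc1O | intermediate
45 | target | C[C@@H]1CC=C2[C@@H](CCC[C@@]2(C)CC[C@@]2(C)C3=CCCC(C)(C)[C@H]3CC[C@@H]2C)[C@]1(C)Cc1cc(OS(=O)(=O)O)ccc1OS(=O)(=O)O | target

**Totals and risks**

Total: 25 steps. Longest linear sequence: 17 steps (1–10, then 19–25); the other branch (11–18, then 19–25) has 15.

Step 4. The organocopper may displace the picolinate directly at the α-carbon, or fail to reach the γ-carbon next to the gem-dimethyl group, so that the transfer of configuration to C5′ is eroded. The fallback replaces the organometallic C–C bond formation by a sigmatropic one; it sets out from 3 and comes back at 8. Ketone 3 is reduced with the (R)-configured CBS catalyst to the enantiomeric alcohol (1S)-2-bromo-4,4-dimethylcyclohex-2-en-1-ol F1, which is esterified (EDC, DMAP) with 3-(2-methyl-1,3-dioxolan-2-yl)propanoic acid to ester F2. LiN(iPr)2 and Me3SiCl give silyl ketene acetal F3, whose suprafacial Ireland–Claisen rearrangement places the chain on C5′ on the face of the C–O bond as silyl ester F4, hydrolysed at pH 5 to acid F5. Barton reductive decarboxylation through thiohydroxamate ester F6 (1-hydroxypyridine-2(1H)-thione, DCC; tBuSH, hν) gives ketal 8, which is hydrolysed to 9 as in step 4.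

Step 5. The potassium enolate may condense with a second ketone molecule, or the vinylpalladium species may be reduced before the C–C bond forms. The fallback closes ring C by an aldol condensation instead; it sets out from 9 and comes back at 11. Miyaura borylation of the vinyl bromide (bis(pinacolato)diboron, PdCl2(PPh3)2, PPh3, KOPh, toluene, 50 °C) gives boronate F7, NaBO3·4H2O in THF–H2O oxidises the C–B bond to the 1,5-diketone F8, and pyrrolidine–AcOH closes the cyclohexenone 11. The mild amine conditions are chosen because C5′ is α to a ketone in F8 and could epimerise under stronger base.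

Step 15. Hydrogen abstraction gives an allyl radical that may be oxygenated at C10 instead of C6, or the oxidation may stop at the mixed peroxide. The fallback is a carbonyl transposition instead of a C–H oxidation; it sets out from 21 and comes back at 24. Ketone 21 is dehydrogenated with 2-iodoxybenzoic acid (DMSO, 70 °C) to enone F9, epoxidised (H2O2, NaOH, MeOH) to epoxy ketone F10, rearranged with hydrazine hydrate and AcOH (Wharton transposition) to allylic alcohol F11, and oxidised with MnO2 to 24.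

**Further compounds**

F1 | step 4 | (1S)-2-bromo-4,4-dimethylcyclohex-2-en-1-ol | O[C@H]1CCC(C)(C)C=C1Br
F2 | step 4 | (1S)-2-bromo-4,4-dimethylcyclohex-2-en-1-yl 3-(2-methyl-1,3-dioxolan-2-yl)propanoate | CC1(CCC(=O)O[C@H]2CCC(C)(C)C=C2Br)OCCO1
F3 | step 4 | trimethylsilyl ketene acetal of F2 | CC1(CC=C(O[Si](C)(C)C)O[C@H]2CCC(C)(C)C=C2Br)OCCO1
F4 | step 4 | trimethylsilyl 2-[(1R)-2-bromo-6,6-dimethylcyclohex-2-en-1-yl]-3-(2-methyl-1,3-dioxolan-2-yl)propanoate (both C2 epimers) | C[Si](C)(C)OC(=O)C(CC1(C)OCCO1)[C@H]1C(Br)=CCCC1(C)C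
F5 | step 4 | 2-[(1R)-2-bromo-6,6-dimethylcyclohex-2-en-1-yl]-3-(2-methyl-1,3-dioxolan-2-yl)propanoic acid (both C2 epimers) | OC(=O)C(CC1(C)OCCO1)[C@H]1C(Br)=CCCC1(C)C
F6 | step 4 | 2-thioxopyridin-1(2H)-yl ester of F5 | S=c1ccccn1OC(=O)C(CC1(C)OCCO1)[C@H]1C(Br)=CCCC1(C)C
F7 | step 5 | 4-[(1S)-6,6-dimethyl-2-(4,4,5,5-tetramethyl-1,3,2-dioxaborolan-2-yl)cyclohex-2-en-1-yl]butan-2-one | CC(=O)CC[C@H]1C(B2OC(C)(C)C(C)(C)O2)=CCCC1(C)C
F8 | step 5 | 3,3-dimethyl-2-(3-oxobutyl)cyclohexan-1-one (C2 configured as C5′ of 9) | CC(=O)CC[C@H]1C(=O)CCCC1(C)C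
F9 | step 15 | tert-butyl 2-(1,2-dimethyl-6-oxocyclohex-4-en-1-yl)acetate (stereocentres as in 21) | C[C@@H]1CC=CC(=O)[C@]1(C)CC(=O)OC(C)(C)C
F10 | step 15 | tert-butyl 2-(4,5-epoxy-1,2-dimethyl-6-oxocyclohexyl)acetate (stereocentres as in 21; epoxide diastereomers) | C[C@@H]1CC2OC2C(=O)[C@]1(C)CC(=O)OC(C)(C)C
F11 | step 15 | tert-butyl 2-(4-hydroxy-1,6-dimethylcyclohex-2-en-1-yl)acetate (stereocentres as in 21; carbinol epimers) | C[C@@H]1CC(O)C=C[C@]1(C)CC(=O)OC(C)(C)C
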